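All runs come from a simulation with constants of no real substance.

Thursday's run stalls at 0.459 M of target, with 0.501 M of coupling partner still there. Starting material is the limiting reagent of that charge, yet 0.341 M of it has not become target at 18 h. Suppose it leaks away by itself, first order, while coupling runs first order in each partner. Then each bit of partner spent costs starting material in the ratio of a fixed level to the current [coupling partner]. Call that level the break-even partner level: the [coupling partner] at which coupling and leak run equally fast. Summed up to the stall, and counting whatever has not become target as leaked, it is the starting material not turned, divided by the natural log of start [coupling partner] over stall [coupling partner]. Thursday's run reads 0.524 M.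

| flask | starting material | coupling partner | time |
|---|---|---|---|
| Thursday's | 0.800 M | 0.960 M |  |
| Friday's | 1.60 M | 0.960 M |  |
| Saturday's | 0.800 M | 1.40 M |  |
| Tuesday's | 0.400 M | 0.480 M | 18 h |

- Thursday's run (time / h: [target] / M): 3.6: 0.277; 7.2: 0.380; 11: 0.432; 14: 0.455; 18: 0.459
- Friday's run (time / h: [target] / M): 3.6: 0.496; 7.2: 0.675; 11: 0.741; 14: 0.785; 18: 0.790
- Saturday's run (time / h: [target] / M): 3.6: 0.371; 7.2: 0.487; 11: 0.530; 14: 0.552; 18: 0.555

(standard deviation of a reading: 0.004 M)

- reaction order in [starting material] at the outset, round the charge of the Thursday's run, defined at two percent of the starting material turned into target (one fixed amount of target, the same in the runs compared)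
- reaction order in [coupling partner] at the outset, round the charge of the Thursday's run, defined at two percent of the starting material turned into target
- target in the Tuesday's run at 18 h, as a share of the starting material charged

- Overall: starting material + coupling partner -> target.
- Constant volume, constant temperature.
- Readings of a species count what is bound in complexes too.
- "The second partner" is coupling partner.
- An order is taken over about fifteen percent of the charge, up and down.

Raise the starting material, as Friday's run does. By hand, more partner gets spent, coupling slows late, and the share turned should fall. It does: 49.4% against Thursday's 57.4%. Friday's level reads 0.468 M.

Raise the partner, as Saturday's run does. By hand, coupling gains on the leak. The share climbs to 69.4%, and Saturday's level reads 0.485 M.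

The shares run from 49.4% to 69.4%, the readings of the level from 0.468 M to 0.524 M, so take the break-even partner level frozen at the mean, 0.493 M.

Now halve both charges of Thursday's run, as Tuesday's run does. By hand, the partner falls against a fixed break-even, so the share should drop. My own reckoning with the frozen level gives 44.1%. The forecast says 41%, lower than mine, with orders of 0.95 in starting material and 1 in coupling partner, finding “early kinetics are close to first order in each partner”.

Tuesday's run gives 38.4%, and the orders round Thursday's charge are 1.0 in starting material and 1.1 in coupling partner.

    2 coupling partner ⇌ reagent dimer, settled at all times (24.30 L mol⁻¹)
    starting material + reagent dimer → target + coupling partner (0.3636 L mol⁻¹ h⁻¹)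
    starting material → decomposed substrate (0.08892 h⁻¹)
    starting material + coupling partner + target → 2 target (0.7308 L² mol⁻² h⁻¹)

The leak is the conversion of starting material into decomposed substrate: without it, Tuesday's run would give 62.0% instead of 38.4%. Read back from the result, counting whatever has not become target as leaked, Tuesday's run has a level of 0.638 M, above the frozen 0.493 M. In Friday's run, half the starting material charged has become target at 18.0 h. There the frozen level puts the starting material lost to the leak at 0.882 M, against 0.800 M not turned by subtraction.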